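## The problem

Target 27 is a cis-fused bicyclo[5.3.0]decene (daucane type) with four oxygenated ring carbons and a free phenol. The numbering used throughout is: ring A (five-membered) = C1 (acetoxy CH), C2 (CH2), C3 (methyl-bearing fusion carbon), C9 (fusion CH), C10 (isopropyl carbinol); ring B (seven-membered) = C3, C4 (free CHOH), C5 (CH2), C6 (methyl-bearing alkene carbon), C7 (alkene CH), C8 (aroyloxy CH), C9. β is the face carrying the C3 methyl and H-9; in this numbering 27 is 1S,3S,4S,8S,9R,10R, i.e. 1β-OAc, 10β-OH/10α-isopropyl, 4β-OH and 8α-aroyloxy.

- **Stereocentres.** Six stereocentres are spread over eight of the ten ring atoms, and the quaternary C3 beside C9–H fixes a cis ring fusion. Once that fusion exists the bicycle is folded, and its convex β face can direct a syn-dihydroxylation of ring A (C1, C10) and hydride delivery to C8. C4, next to the quaternary carbon, has no such obvious controller.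
- **Differentiation.** The four ring oxygens are in four different states: acetate on secondary C1, free tertiary OH on C10, free secondary OH on C4, and an aroyl ester on allylic C8. The two secondary carbinols C1 and C4 are sterically alike, so the order of acylations must be planned.
- **Sensitive groups.** The allylic aroyl ester ionises under strong acid and is cleaved by base or hydride. The C1 acetate does not survive base. Whenever C8 is a carbonyl, C9–H becomes epimerisable and the C10 oxygen becomes a β-leaving group. The trisubstituted alkene rules out hydrogenolytic deprotection.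
- **Enabling feature.** C4 and C8 are both carbinol carbons, they sit on adjacent ring A carbons (C3 and C9) on the same face, and they are bridged by a three-carbon isobutene unit C5–C6(CH3)=C7. Ring B is therefore a cis-1,2-diformylcyclopentane joined to a 2-methylenepropane-1,3-diyl dianion equivalent through C7–C8 and C4–C5.

## Retrosynthesis

**27 ⇒ 26 ⇒ 25 ⇒ 24 (no skeletal bond cut).** The two silyl ethers of 26 (on O4 and on the phenol) are removed together in the last step; fluoride is the one deprotection that both esters and the allylic system tolerate. The C1 acetate of 26 is put on diol 25 while C4–OH is still silylated, so the only acylable hydroxyl is C1–OH (C10–OH is tertiary). Diol 25 comes from acetonide 24. Against a route with free hydroxyls, this order removes every C1/C4 selectivity question at the cost of one protecting group. The forward steps must be mild enough for the allylic ester.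

**24 ⇒ 21 + 22 (C8 O–acyl bond).** The aroyl group is introduced late from the purchasable acid 22, because the allylic ester is the most fragile group of the target. What is asked is an 8α-alcohol 21 and an acylation strong enough for a flanked secondary carbinol.

**21 ⇒ 20 ⇒ 19 ⇒ 18 ⇒ 17 (functional group changes only).** Alcohol 21 comes from enone 20 by 1,2-reduction. Enone 20 comes from the β,γ-unsaturated ketone 19 by moving an exocyclic methylene into conjugation, so the C6 methyl and the C6=C7 position are dictated by the C8 carbonyl and the alkene cannot drift to C5=C6. Ketone 19 comes from hydroxy ketone 18 by silylation, and 18 from diol 17 by oxidation of the C8 carbinol alone. This sequence discards the C8 configuration made in the annulation and keeps only C4 from it. What is asked is site-selective oxidation of C8–OH beside C4–OH.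

**17 ⇒ 12 + 14 (cut C7–C8 and C4–C5; key step).** Both cut bonds end at carbinol carbons, so the natural polarity is two aldehydes and a bis-allyl nucleophile. Compared with cutting ring A bonds or the fusion bond C3–C9, this cut removes ring B completely and two stereocentres at once. It leaves cis-dialdehyde 12, a cyclopentane that still holds C1, C3, C9 and C10, and the three-carbon reagent 14, which carries the future C6 methyl as its methylene. The forward reaction needs the iodide end of 14 to react first, carbocyclisation of the silane end onto the second aldehyde without capture of a lactol-derived oxocarbenium ion, and the β configuration at C4.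

**14 ⇒ 13.** Halide exchange on the commercial chloride 13.

**12 ⇒ 11 ⇒ 10 ⇒ 9 ⇒ 8 (reconnect C4–C8; then C1–O and C10–O).** The two formyl carbons of 12 are reconnected as the cis-cyclobutane-1,2-diol 11, so the cis relation of the formyl groups, and of C3-methyl to H-9, is inherited from a four-membered ring and needs no control. Diol 11 is unmasked from carbonate 10. The ring A glycol of 10 is an acetonide so that it survives glycol cleavage and base. The glycol 9 arises by syn-dihydroxylation of the C1=C10 alkene of 8 from the face opposite the cyclobutane. What is asked is convex-face selectivity, which sets C1 and C10 together.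

**8 ⇒ 6 + 7 (cut C10–isopropyl); 6 ⇒ 4 via 5.** The isopropyl group is joined to C10 by cross-coupling of the Grignard reagent 7 with enol triflate 6, which places the alkene exactly at C1=C10. Triflate 6 comes from ketone 4 through enolate 5. What is asked is enolisation away from the ring-fusion carbon and a coupling that spares the cyclic carbonate.

**4 ⇒ 3 ⇒ 1 + 2 (cut C3–C4 and C8–C9).** The photocycloaddition of enone 1 with vinylene carbonate 2 forms the quaternary C3, the cis-related C9, and brings C4 and C8 in as a masked dialdehyde. Both components are commodity chemicals. The adduct 3 is racemic, so it is resolved at once to 4 before material is invested.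

## Roads not taken

**Alternative 1: Pauson–Khand closure of both rings.** The cut is C3–C9, C1–C2 and C1–C10. In the forward sense the Co2(CO)8 complex of the C9≡C10 alkyne of the acyclic dienyne A1 would combine with its C3=C2 alkene and CO to give cyclopentenone A2.
- Merits: both rings and the quaternary C3 form in one step. The C4 and C8 oxygens of A1 are already differentiated (silyl and p-methoxybenzyl) and can be set by asymmetric synthesis of an open chain. Neither a resolution nor a site-selective oxidation is needed, and in both respects this road is better than the chosen one.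
- Weak points: the ring closed by C3–C9 is seven-membered, the least reliable mode of the reaction, and only the Z alkene C6=C7 of A1 helps. The alkene partner is 1,1-disubstituted and must create a quaternary centre with facial control from remote C4/C8. A2 still lacks C9–H, the C10 carbinol and the C1 carbinol; these need reduction at the fully substituted C9, α-hydroxylation at C10 and C1 reduction, all under substrate control on a flexible ring.
- Comparison: the chosen plan sets against this a key step of a known reaction type that closes only ring B, with the ring A stereocentres already fixed on a rigid precursor.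

**Alternative 2: allenylsilane (3+2) annulation onto a cycloheptenone.** The cut is C2–C3 and C9–C10. TiCl4 would promote addition of allenylsilane A4 to the β-carbon C3 of enone A3, followed by silyl shift and ring closure at C9 to give silylcyclopentene A5.
- Merits: the quaternary centre and the cis fusion arise together. The vinylsilane marks C1/C10 for oxygenation. The C8 ketone and C4 silyl ether of A5 are differentiated from the start, which the chosen plan achieves only by steric discrimination.
- Weak points: A3 is a β,β-disubstituted enone with a γ-silyloxy group. It is a sluggish acceptor and is prone to ionisation under TiCl4, and the face of attack must be controlled by C4 alone. A5 lacks the C6 methyl and the C6=C7 alkene, so dehydrogenation, conjugate methylation and re-oxidation must follow. The vinylsilane still has to become the β-glycol, the same facial question as in the chosen route but later. An enantioselective source of A3 is also needed.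
- Comparison: the chosen plan brings C5–C7 with the methyl carbon in one reagent and needs no ring B adjustment beyond alkene migration.

**Alternative 3: ketyl pinacol closure of ring A.** The cut is C1–C10. SmI2 would couple the C1 aldehyde and the C10 isopropyl ketone of keto aldehyde A6 to give cis-diol A7.
- Merits: both ring A carbinols are set in the last carbon–carbon bond formation, cis through samarium chelation. The endgame (acetylation, ether-to-ester exchange at C8, desilylation) is shorter than the chosen one, and C4/C8 are differentiated.
- Weak points: A6 already contains the seven-membered ring with the contiguous centres C3, C4, C8 and C9, so the hardest part of the problem is only postponed and no short route to A6 is apparent. The C10 ketyl has an allylic ether at C8 in the β position, which invites reductive elimination. The C10 configuration depends on the rotamer of a hindered ketone.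
- Comparison: the chosen plan spends its key step on exactly the part that this road leaves open, starting from a cyclopentane available in eight steps.

Key step: step 10

Remarks on the chemistry (assumptions):
- Acid 22 is taken as purchasable.
- Racemic 3 is written with relative configuration only.
- The C8 configuration of 16 and 17 is the one predicted by the Felkin–Anh model; it is erased in step 11, so its epimer serves equally.

## Route

Step 1
Reactants: 1 3-methylcyclopent-2-en-1-one; 2 vinylene carbonate
Product: 3 rac-(cis,anti,cis)-5-methyl-2-oxobicyclo[3.2.0]heptane-6,7-diyl carbonate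
Conditions: hν (350 nm, Pyrex), 2 (5 equiv), acetone, 0 °C
Reagents that add atoms: none
Why: Enone–alkene [2+2] photocycloaddition through the enone triplet; the five-membered enone can only give the cis-fused cyclobutane, the carbonate should take the exo (anti) position, and the symmetric alkene raises no regiochemical question.

Step 2
Reactants: 3 rac-(cis,anti,cis)-5-methyl-2-oxobicyclo[3.2.0]heptane-6,7-diyl carbonate
Product: 4 (1R,5S,6R,7S)-5-methyl-2-oxobicyclo[3.2.0]heptane-6,7-diyl carbonate
Conditions: alcohol dehydrogenase (variant picked from a panel to leave 4 unreduced), NAD+ (cat.), i-PrOH (10 vol %), phosphate buffer pH 7.0, 30 °C, stopped near half conversion; chromatography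
Reagents that add atoms: none
Why: Enzymatic kinetic resolution by enantiomer-selective ketone reduction: with the enzyme so picked, the face of hydride delivery coincides with the open exo face only in the unwanted enantiomer, which should be reduced to its endo alcohol, while in 4 the same face is the concave one blocked by the cyclobutane, so 4 should remain.

Step 3
Reactants: 4 (1R,5S,6R,7S)-5-methyl-2-oxobicyclo[3.2.0]heptane-6,7-diyl carbonate
Product: 6 5-methyl-6,7-(carbonyldioxy)bicyclo[3.2.0]hept-2-en-2-yl trifluoromethanesulfonate (configuration as in 4), via potassium enolate 5 (not isolated)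
Conditions: KN(SiMe3)2, THF, −78 °C; then PhNTf2, −78 → 0 °C
Reagents that add atoms: N-phenylbis(trifluoromethanesulfonimide), O=S(=O)(N(c1ccccc1)S(=O)(=O)C(F)(F)F)C(F)(F)F
Why: Kinetic enolisation and O-sulfonylation; the hindered amide base removes a proton from the C1 methylene and not from the C9 methine at the strained four-ring fusion, and it does not attack the carbonate.

Step 4
Reactants: 6 enol triflate; 7 isopropylmagnesium chloride
Product: 8 5-methyl-2-(propan-2-yl)bicyclo[3.2.0]hept-2-ene-6,7-diyl carbonate (configuration as in 4; core C1=C10 alkene, isopropyl on C10)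
Conditions: Fe(acac)3 (5 mol %), THF/NMP, −30 °C
Reagents that add atoms: none
Why: Iron-catalysed Kumada-type cross-coupling of an alkenyl triflate with an alkyl Grignard reagent; the coupling is fast at low temperature, so the cyclic carbonate should be spared, and the alkene position is that of the triflate.

Step 5
Reactants: 8 isopropyl alkene
Product: 9 glycol of 8 with core 1β-OH and 10β-OH (10α-isopropyl), both hydroxyls on the face opposite the cyclobutane
Conditions: OsO4 (2 mol %), NMO, acetone/H2O, rt
Reagents that add atoms: osmium tetroxide as oxygen carrier, O=[Os](=O)(=O)=O; N-methylmorpholine N-oxide, C[N+]1([O-])CCOCC1; water, O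
Why: Upjohn syn-dihydroxylation; the reagent should add to the convex face of the bicyclo[3.2.0]heptene, away from the allylic cyclobutane bond, which sets C1 and C10 together as the β-cis-glycol and pushes the isopropyl group to the α side.

Step 6
Reactants: 9 glycol
Product: 10 1β,10β-O-isopropylidene acetal of 9
Conditions: 2,2-dimethoxypropane, PPTS (cat.), acetone, rt
Reagents that add atoms: 2,2-dimethoxypropane, COC(C)(C)OC
Why: Acid-catalysed transacetalisation of a cis-1,2-diol; the dioxolane protects the ring A glycol against glycol cleavage and ties down the tertiary oxygen for the carbonyl chemistry to come.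

Step 7
Reactants: 10 acetonide carbonate
Product: 11 cis-cyclobutane-1,2-diol (core C4–OH and C8–OH on the four-membered ring, acetonide intact)
Conditions: K2CO3 (cat.), MeOH, 0 °C → rt
Reagents that add atoms: none
Why: Base-catalysed methanolysis of the strained cyclic carbonate (transesterification to dimethyl carbonate); the acetonide is inert to base.

Step 8
Reactants: 11 cyclobutanediol
Product: 12 cis-dialdehyde: cyclopentane with C3 (β-CH3, α-CHO = C4), C9 (β-H, α-CHO = C8), C10 (β-O, α-isopropyl), C1 (β-O), C1/C10 oxygens as isopropylidene acetal
Conditions: NaIO4 on silica gel, CH2Cl2, rt; filtered and used at once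
Reagents that add atoms: none
Why: Periodate glycol cleavage of a cis-1,2-diol, helped by release of four-ring strain; neutral, nearly anhydrous conditions should avoid hydrate formation, C9 epimerisation and β-elimination of the C10 oxygen.

Step 9
Reactants: 13 2-(chloromethyl)-3-(trimethylsilyl)prop-1-ene
Product: 14 3-iodo-2-[(trimethylsilyl)methyl]prop-1-ene
Conditions: NaI, acetone, rt, dark
Reagents that add atoms: sodium iodide, [Na+].[I-]
Why: Finkelstein exchange at an allylic chloride, driven by precipitation of NaCl.

Step 10
Reactants: 12 cis-dialdehyde; 14 3-iodo-2-[(trimethylsilyl)methyl]prop-1-ene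
Product: 17 cis-fused bicyclic 4β,8α-diol with 6-methylene (3β-CH3, 9β-H, 10α-isopropyl, 1β,10β-O-isopropylidene), via allyltin reagent 15 (not isolated), via stannyl ether aldehyde 16 (not isolated)
Conditions: SnF2, THF, 0 °C → rt; concentrate, CH2Cl2; BF3·OEt2, −78 → −40 °C; aq. NaHCO3
Reagents that add atoms: none
Why: Divalent tin inserts into the C–I bond of 14 to give the tetravalent allyltin species 15, which adds to the C8 aldehyde (on tertiary C9, less shielded than the neopentyl C4 aldehyde) through a six-membered allyl-transfer transition state and forms C7–C8 while the allylsilane end stays inert. The tin alkoxide 16 is not worked up; BF3·OEt2 then activates the C4 aldehyde, the terminus of the 2-substituted allylsilane attacks it and silicon is lost from the β-silyl cation, which forms C4–C5 and leaves the exocyclic methylene on C6. The closest known reaction type is the stepwise (3+4) annulation of 1,4-dicarbonyl compounds with this bifunctional reagent (tin-mediated Barbier allylation, then Lewis-acid Hosomi–Sakurai cyclisation) to methylenecycloheptanediols. Ring B closes in a 7-exo-trig mode at the aldehyde carbon, eased by the cis disposition of both electrophiles on ring A. C8 should be set by Felkin–Anh addition anti to the C9–C10 bond (8α-OH) and is of no consequence because step 11 removes it. C4 should be set by the cyclisation transition state, in which the BF3-bound oxygen keeps away from the tin-bearing C8 oxygen and from the concave side of ring A and so ends on the β face. The cis fusion is inherited from 12. The step needs the iodide end to react before the silane end, which the reagent secures, and carbocyclisation to outrun ionisation of the C8-alkoxide/C4-aldehyde lactol, which the tin-bound oxygen and the low temperature are meant to secure; either order of attack on the two aldehydes gives the same constitution.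

Step 11
Reactants: 17 4β,8α-diol
Product: 18 4β-hydroxy-6-methylene-8-ketone (acetonide intact)
Conditions: PhI(OAc)2, TEMPO (20 mol %), CH2Cl2, rt
Reagents that add atoms: none
Why: Nitroxyl (oxoammonium) oxidation, which is very sensitive to crowding at the carbinol: C8–OH beside the C9 methine should react, while C4–OH beside quaternary C3 should be much slower.

Step 12
Reactants: 18 hydroxy ketone
Product: 19 4β-(tert-butyldimethylsilyl) ether of 18
Conditions: TBSOTf, 2,6-lutidine, CH2Cl2, −78 → 0 °C
Reagents that add atoms: tert-butyldimethylsilyl trifluoromethanesulfonate, CC(C)(C)[Si](C)(C)OS(=O)(=O)C(F)(F)F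
Why: Silyl triflate silylation of a hindered secondary alcohol; lutidine is too weak a base to enolise the ketone, and the ether protects C4–OH through both later acylations.

Step 13
Reactants: 19 β,γ-unsaturated ketone
Product: 20 conjugated enone: 6-methyl, C6=C7, C8=O, 4β-OTBS
Conditions: DBU (0.2 equiv), CH2Cl2, 0 °C → rt
Reagents that add atoms: none
Why: Base-mediated β,γ- to α,β-enone isomerisation through the dienolate; the C7 protons are activated by both carbonyl and alkene, so a catalytic amidine should suffice and leave C9–H and the β-oxygen on C10 untouched.

Step 14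
Reactants: 20 enone
Product: 21 8α-allylic alcohol (8S), 4β-OTBS, acetonide intact
Conditions: NaBH4, CeCl3·7H2O, MeOH, −78 → −40 °C
Reagents that add atoms: none
Why: Luche 1,2-reduction; hydride should arrive from the convex β face, syn to H-9 and away from the α-isopropyl group on C10, which gives the 8α-carbinol.

Step 15
Reactants: 21 8α-allylic alcohol; 22 4-[(tert-butyldimethylsilyl)oxy]benzoic acid
Product: 24 8α-{4-[(tert-butyldimethylsilyl)oxy]benzoate} of 21, via mixed anhydride 23 (not isolated)
Conditions: 22, 2,4,6-trichlorobenzoyl chloride, Et3N, toluene, rt; then 21, DMAP, rt → 40 °C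
Reagents that add atoms: none
Why: Yamaguchi esterification; DMAP opens mixed anhydride 23 at the less hindered aroyl carbonyl and the acylpyridinium ion acylates the flanked C8–OH with retention at C8.

Step 16
Reactants: 24 acetonide ester
Product: 25 1β,10β-diol (4β-OTBS, aryl OTBS and C8 ester intact)
Conditions: AcOH/H2O (4:1), 45 °C
Reagents that add atoms: none
Why: Acid-catalysed acetal hydrolysis; aqueous acetic acid should cleave the isopropylidene group while the hindered alkyl silyl ether, the aryl silyl ether and the allylic ester of an electron-rich benzoate survive.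

Step 17
Reactants: 25 diol
Product: 26 1β-acetate (10β-OH free)
Conditions: Ac2O, pyridine, DMAP (cat.), CH2Cl2, 0 °C → rt
Reagents that add atoms: acetic anhydride, CC(=O)OC(C)=O
Why: DMAP-catalysed acetylation; the secondary C1–OH is the only acylable hydroxyl, because C10–OH is tertiary and C4–OH and the phenol are silylated.

Step 18
Reactants: 26 bis-silyl ether
Product: 27 target (1S,3S,4S,8S,9R,10R in the core numbering)
Conditions: HF·pyridine, pyridine/THF, 0 °C → rt
Reagents that add atoms: none
Why: Fluoride-driven cleavage of both silyl ethers; the buffered acidic fluoride leaves the acetate and the allylic aroyl ester in place and gives no occasion for acyl migration.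

## Compound list

1 | 3-methylcyclopent-2-en-1-one | CC1=CC(=O)CC1 | starting material
2 | vinylene carbonate | O=C1OC=CO1 | starting material
3 | rac-(cis,anti,cis)-5-methyl-2-oxobicyclo[3.2.0]heptane-6,7-diyl carbonate (racemate, relative configuration shown) | O=C1CC[C@]2(C)[C@H]3OC(=O)O[C@H]3[C@H]12 | intermediate
4 | (1R,5S,6R,7S)-5-methyl-2-oxobicyclo[3.2.0]heptane-6,7-diyl carbonate (bicyclo C1/C5/C6/C7 = core C9/C3/C4/C8) | O=C1CC[C@]2(C)[C@H]3OC(=O)O[C@H]3[C@H]12 | intermediate
5 | potassium enolate of 4 (core C1=C10) | [K+].[O-]C1=CC[C@]2(C)[C@H]3OC(=O)O[C@H]3[C@H]12 | intermediate (not isolated)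
6 | 5-methyl-6,7-(carbonyldioxy)bicyclo[3.2.0]hept-2-en-2-yl trifluoromethanesulfonate, configuration as in 4 | O=S(=O)(OC1=CC[C@]2(C)[C@H]3OC(=O)O[C@H]3[C@H]12)C(F)(F)F | intermediate
7 | isopropylmagnesium chloride | CC(C)[Mg]Cl | starting material
8 | 5-methyl-2-(propan-2-yl)bicyclo[3.2.0]hept-2-ene-6,7-diyl carbonate, configuration as in 4 | CC(C)C1=CC[C@]2(C)[C@H]3OC(=O)O[C@H]3[C@H]12 | intermediate
9 | glycol of 8: core 1β-OH, 10β-OH, 10α-isopropyl, cyclobutane carbonate intact | O[C@H]1C[C@]2(C)[C@H]3OC(=O)O[C@H]3[C@@H]2[C@]1(O)C(C)C | intermediate
10 | 1β,10β-O-isopropylidene acetal of 9 | CC1(C)O[C@H]2C[C@]3(C)[C@H]4OC(=O)O[C@H]4[C@@H]3[C@]2(O1)C(C)C | intermediate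
11 | cis-cyclobutane-1,2-diol from 10 (core C4–OH, C8–OH) | CC1(C)O[C@H]2C[C@]3(C)[C@@H](O)[C@@H](O)[C@@H]3[C@]2(O1)C(C)C | intermediate
12 | ring A cis-dialdehyde (3β-CH3, 9β-H, formyl groups C4 and C8 α, 10α-isopropyl, 1β,10β-O-isopropylidene) | CC1(C)O[C@H]2C[C@](C)(C=O)[C@H](C=O)[C@]2(O1)C(C)C | intermediate
13 | 2-(chloromethyl)-3-(trimethylsilyl)prop-1-ene | C[Si](C)(C)CC(=C)CCl | starting material
14 | 3-iodo-2-[(trimethylsilyl)methyl]prop-1-ene | C[Si](C)(C)CC(=C)CI | intermediate
15 | difluoro(iodo){2-[(trimethylsilyl)methyl]prop-2-en-1-yl}stannane | C[Si](C)(C)CC(=C)C[Sn](F)(F)I | intermediate (not isolated)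
16 | C8 adduct of 12: C8 is (S)-CH(OSnF2I)CH2C(=CH2)CH2SiMe3, C4 formyl intact | CC1(C)O[C@H]2C[C@](C)(C=O)[C@H]([C@@H](O[Sn](F)(F)I)CC(=C)C[Si](C)(C)C)[C@]2(O1)C(C)C | intermediate (not isolated)
17 | cis-fused bicyclo[5.3.0]decane 4β,8α-diol with 6-methylene, 3β-CH3, 9β-H, 10α-isopropyl, 1β,10β-O-isopropylidene | CC1(C)O[C@H]2C[C@]3(C)[C@@H](O)CC(=C)C[C@H](O)[C@@H]3[C@]2(O1)C(C)C | intermediate
18 | 4β-hydroxy-6-methylene-8-ketone | CC1(C)O[C@H]2C[C@]3(C)[C@@H](O)CC(=C)CC(=O)[C@@H]3[C@]2(O1)C(C)C | intermediate
19 | 4β-(tert-butyldimethylsilyloxy)-6-methylene-8-ketone | CC1(C)O[C@H]2C[C@]3(C)[C@@H](O[Si](C)(C)C(C)(C)C)CC(=C)CC(=O)[C@@H]3[C@]2(O1)C(C)C | intermediate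
20 | 4β-(tert-butyldimethylsilyloxy)-6-methyl-6-en-8-one | CC1(C)O[C@H]2C[C@]3(C)[C@@H](O[Si](C)(C)C(C)(C)C)CC(C)=CC(=O)[C@@H]3[C@]2(O1)C(C)C | intermediate
21 | 8α-allylic alcohol (8S) from 20 | CC1(C)O[C@H]2C[C@]3(C)[C@@H](O[Si](C)(C)C(C)(C)C)CC(C)=C[C@H](O)[C@@H]3[C@]2(O1)C(C)C | intermediate
22 | 4-[(tert-butyldimethylsilyl)oxy]benzoic acid | CC(C)(C)[Si](C)(C)Oc1ccc(cc1)C(O)=O | starting material
23 | 4-[(tert-butyldimethylsilyl)oxy]benzoic 2,4,6-trichlorobenzoic anhydride | CC(C)(C)[Si](C)(C)Oc1ccc(cc1)C(=O)OC(=O)c1c(Cl)cc(Cl)cc1Cl | intermediate (not isolated)
24 | 8α-{4-[(tert-butyldimethylsilyl)oxy]benzoate} of 21 | CC1(C)O[C@H]2C[C@]3(C)[C@@H](O[Si](C)(C)C(C)(C)C)CC(C)=C[C@H](OC(=O)c4ccc(O[Si](C)(C)C(C)(C)C)cc4)[C@@H]3[C@]2(O1)C(C)C | intermediate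
25 | 1β,10β-diol from 24 (both silyl ethers and C8 ester intact) | O[C@H]1C[C@]2(C)[C@@H](O[Si](C)(C)C(C)(C)C)CC(C)=C[C@H](OC(=O)c3ccc(O[Si](C)(C)C(C)(C)C)cc3)[C@@H]2[C@]1(O)C(C)C | intermediate
26 | 1β-acetate of 25 | CC(=O)O[C@H]1C[C@]2(C)[C@@H](O[Si](C)(C)C(C)(C)C)CC(C)=C[C@H](OC(=O)c3ccc(O[Si](C)(C)C(C)(C)C)cc3)[C@@H]2[C@]1(O)C(C)C | intermediate
27 | target: 1β-acetoxy-4β,10β-dihydroxy-8α-(4-hydroxybenzoyloxy)-3β,6-dimethyl-10α-isopropyl cis-bicyclo[5.3.0]dec-6-ene (1S,3S,4S,8S,9R,10R) | CC(=O)O[C@H]1C[C@]2(C)[C@@H](O)CC(C)=C[C@H](OC(=O)c3ccc(O)cc3)[C@@H]2[C@]1(O)C(C)C | target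

## Step count and risks

Total step count: 18. Longest linear sequence: 17 steps (steps 1–8 and 10–18); step 9 is a one-step branch.

**Step 10 (key step).** The C8 alkoxide may add to the C4 aldehyde, and Lewis-acid ionisation of that lactol followed by allylsilane capture would close an oxygen bridge between C4 and C8 instead of leaving two hydroxyls. The facial control at C4 may also be incomplete, since it rests on a seven-membered transition state.

**Step 11.** The site selectivity between two flanked secondary carbinols may be low or reversed, and over-oxidation may follow. The fallback sets out from 17 and uses the same steric bias the other way: if C4–OH is the more accessible hydroxyl, TBSCl/imidazole in DMF should silylate it first to the 4-silyl ether 8-alcohol F1, and Dess–Martin oxidation of its C8–OH returns to the route at 19. Any regioisomer would be desilylated and recycled.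

**Step 2.** The dehydrogenase may not accept the tricyclic ketone or may discriminate its enantiomers poorly. The fallback sets out from 3 and is physical: preparative chromatography on a chiral stationary phase with supercritical CO2 returns to the route at 4 and makes no new compound.

**Step 4.** The Grignard reagent may add to the cyclic carbonate, and β-hydride processes in the iron cycle may reduce the triflate or isomerise the isopropyl group. The fallback sets out from 6: Suzuki–Miyaura coupling with isopropenylboronic acid pinacol ester (Pd(PPh3)4, K3PO4, dioxane/H2O) should give the isopropenyl diene F2. Hydrogenation over RhCl(PPh3)3 should saturate only the 1,1-disubstituted alkene, which returns to the route at 8.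

**Step 14.** Hydride delivery to C8 may show poor facial selectivity on the flexible seven-membered enone. The fallback sets out from 20: if reduction favours the 8β-alcohol F3, it is esterified with acid 22 under Mitsunobu conditions (PPh3, diisopropyl azodicarboxylate, toluene). This inverts C8 while installing the aroyl group and returns to the route at 24.

**Step 16.** The acid needed for the acetal may ionise the allylic aroyloxy group or remove silyl groups early. The fallback sets out from 20 and takes the acetonide off before the allylic ester exists. Aqueous acetic acid on the enone should give the enone diol F4. Acetylation (Ac2O, pyridine, DMAP) gives the enone 1-acetate F5. Luche reduction gives the 8α-allylic alcohol 1-acetate F6. Yamaguchi esterification with 23 (from 22) returns to the route at 26.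

## Further compounds

F1 | step 11 | 4β-(tert-butyldimethylsilyloxy)-6-methylene-8α-alcohol | CC1(C)O[C@H]2C[C@]3(C)[C@@H](O[Si](C)(C)C(C)(C)C)CC(=C)C[C@H](O)[C@@H]3[C@]2(O1)C(C)C
F0 | step 2 | none | none
F2 | step 4 | 5-methyl-2-(prop-1-en-2-yl)bicyclo[3.2.0]hept-2-ene-6,7-diyl carbonate, configuration as in 4 | C=C(C)C1=CC[C@]2(C)[C@H]3OC(=O)O[C@H]3[C@H]12
F3 | step 14 | 8β-allylic alcohol (C8 epimer of 21) | CC1(C)O[C@H]2C[C@]3(C)[C@@H](O[Si](C)(C)C(C)(C)C)CC(C)=C[C@@H](O)[C@@H]3[C@]2(O1)C(C)C
F4 | step 16 | enone 1β,10β-diol (acetonide of 20 removed) | O[C@H]1C[C@]2(C)[C@@H](O[Si](C)(C)C(C)(C)C)CC(C)=CC(=O)[C@@H]2[C@]1(O)C(C)C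
F5 | step 16 | enone 1β-acetate | CC(=O)O[C@H]1C[C@]2(C)[C@@H](O[Si](C)(C)C(C)(C)C)CC(C)=CC(=O)[C@@H]2[C@]1(O)C(C)C
F6 | step 16 | 8α-allylic alcohol 1β-acetate | CC(=O)O[C@H]1C[C@]2(C)[C@@H](O[Si](C)(C)C(C)(C)C)CC(C)=C[C@H](O)[C@@H]2[C@]1(O)C(C)C
A1 | alternative 1 | acyclic dienyne with C3=C2 alkene, Z-C6=C7 alkene, C9≡C10 alkyne, 4-silyl and 8-(4-methoxybenzyl) ethers | C=C(C)[C@@H](O[Si](C)(C)C(C)(C)C)C/C(C)=C\[C@H](OCc1ccc(OC)cc1)C#CC(C)C
A2 | alternative 1 | bicyclic 2-isopropylcyclopentenone with angular methyl | O=C1C[C@]2(C)[C@@H](O[Si](C)(C)C(C)(C)C)CC(C)=C[C@H](OCc3ccc(OC)cc3)C2=C1C(C)C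
A3 | alternative 2 | 4-(tert-butyldimethylsilyloxy)-3-methylcyclohept-2-en-1-one | CC1=CC(=O)CCC[C@@H]1O[Si](C)(C)C(C)(C)C
A4 | alternative 2 | trimethyl(4-methylpenta-1,2-dien-3-yl)silane | C=C=C(C(C)C)[Si](C)(C)C
A5 | alternative 2 | cis-fused bicyclic C8 ketone with C1-silyl C1=C10 alkene | C[Si](C)(C)C1=C(C(C)C)[C@H]2C(=O)CCC[C@H](O[Si](C)(C)C(C)(C)C)[C@@]2(C)C1
A6 | alternative 3 | cycloheptene keto aldehyde (C1 formyl on the C2 methylene, C10 isopropyl ketone on C9) | O=CC[C@]1(C)[C@@H](O[Si](C)(C)C(C)(C)C)CC(C)=C[C@H](OCc2ccc(OC)cc2)[C@@H]1C(=O)C(C)C
A7 | alternative 3 | bicyclic cis-1,2-diol | O[C@H]1C[C@]2(C)[C@@H](O[Si](C)(C)C(C)(C)C)CC(C)=C[C@H](OCc3ccc(OC)cc3)[C@@H]2[C@]1(O)C(C)C
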